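**Retrosynthetic overview**

1. Target 21 comes from photolysis of a (3S) mixed acetal 20 made from racemic galbinic acid 19 and (S)-1-(2-nitrophenyl)ethanol (20 is separable from its (3R) epimer); 19 comes from BCl3 unmasking of the protected depsidone 18.
2. Key disconnection: the O–C(=O) bridge of ring C (the seven-membered 1,4-dioxepinone) is taken out as CO2. This leaves diaryl ether 15, with iodine on ring A (on the carbon between the methyl-bearing and the ether-bearing carbons) and fluorine on ring B.
3. Enabling feature: in the closed phthalide form, the lactone carbonyl C1 of ring D sits on C7a, which is para to C5 of ring B (the carbon that ends up with the ester oxygen). That C–F is therefore an SNAr site, and the ether oxygen on the neighbouring C4 holds the ring A carboxylate within reach for a seven-membered closure.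
4. Diaryl ether 12 comes from SNAr of phenol 2 on the ring-opened formyl carboxylate of 10, where the aldehyde ortho to C4–F (not the lactone) is the activator: ring–chain tautomerism of ring D switches the substitution site between the two fluorines.
5. Ring order: arenes A and B are bought; ring D is made first (two directed lithiations on 2,3-difluoro-6-methoxybenzaldehyde, steps 4 and 5); ring C is made last (step 10).

Key step: step 10

Assumption (remark on the chemistry): the lactol carbon of ring D is the only stereocentre and can epimerise through the ring-opened formyl acid under acid or base. It is taken to hold its configuration in neutral aprotic solution at or below room temperature. It is therefore carried racemic, fixed at the end as a stable mixed acetal, and released last by a reaction that does not touch its bonds. Phthalide numbering is used for rings B and D: C1 lactone carbonyl, C3 lactol carbon, C4 ether carbon, C5 ester-oxygen carbon, C6 CH2O-bearing carbon, C7 phenol carbon.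

**Route**

Step 1
Reactants: 1 2,6-dimethoxy-4-methylbenzaldehyde
Product: 2 2-hydroxy-6-methoxy-4-methylbenzaldehyde
Conditions: BCl3 (1.05 equiv), CH2Cl2, −78 → 0 °C; then H2O
Reagents that add atoms: none
Why: Chelation-controlled aryl methyl ether cleavage, in which BCl3 bridges the aldehyde oxygen and one ortho methoxy oxygen and chloride removes that methyl group; the two methoxy groups are equivalent and the boron chelate of the first phenoxide should stop the second cleavage.

Step 2
Reactants: 3 2,3-difluoro-6-methoxybenzaldehyde
Product: 4 (2,3-difluoro-6-methoxyphenyl)methanol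
Conditions: NaBH4, MeOH, 0 °C
Reagents that add atoms: none
Why: Borohydride reduction of an aryl aldehyde to the benzylic alcohol that will become the acetoxymethyl carbon.

Step 3
Reactants: 4 (2,3-difluoro-6-methoxyphenyl)methanol
Product: 5 1,2-difluoro-4-methoxy-3-[(methoxymethoxy)methyl]benzene
Conditions: MOMCl, iPr2NEt, CH2Cl2, 0 °C → rt
Reagents that add atoms: chloromethyl methyl ether, COCCl
Why: Standard methoxymethyl ether formation, which gives an achiral, base-stable mask for the two lithiations and the SNAr step and is removable by methanolic acid.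

Step 4
Reactants: 5 1,2-difluoro-4-methoxy-3-[(methoxymethoxy)methyl]benzene
Product: 7 2,3-difluoro-5-methoxy-4-[(methoxymethoxy)methyl]benzaldehyde, via aryllithium 6 (not isolated)
Conditions: LiN(iPr)2 (1.1 equiv), THF, −78 °C; DMF, −78 °C; then aq. HCl to pH 5
Reagents that add atoms: N,N-dimethylformamide, CN(C)C=O
Why: Fluorine-directed ortho-lithiation, in which the amide base removes the more acidic of the two ring hydrogens (the one ortho to fluorine), followed by formylation at −78 °C, below the onset of LiF loss to an aryne.

Step 5
Reactants: 7 2,3-difluoro-5-methoxy-4-[(methoxymethoxy)methyl]benzaldehyde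
Product: 10 4,5-difluoro-3-hydroxy-7-methoxy-6-[(methoxymethoxy)methyl]isobenzofuran-1(3H)-one (racemic), via lithium amino alkoxide 8 (not isolated), via ring-lithiated amino alkoxide 9 (not isolated)
Conditions: LiN(Me)CH2CH2NMe2 (from the diamine and n-BuLi), THF, −20 °C; n-BuLi (2.5 equiv), −20 °C; CO2 (g), −78 °C → rt; 1 M HCl to pH 3
Reagents that add atoms: carbon dioxide, O=C=O
Why: Comins-type in situ protection of the aldehyde as a chelating lithium α-amino alkoxide, which together with the methoxy group directs lithiation to the only ring C–H left; carboxylation and acidic work-up release the 2-formylbenzoic acid, which closes to the lactol of ring D with its stereocentre formed without control (corrected in step 12).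

Step 6
Reactants: 10 4,5-difluoro-3-hydroxy-7-methoxy-6-[(methoxymethoxy)methyl]isobenzofuran-1(3H)-one (racemic); 2 2-hydroxy-6-methoxy-4-methylbenzaldehyde
Product: 12 5-fluoro-4-(2-formyl-3-methoxy-5-methylphenoxy)-3-hydroxy-7-methoxy-6-[(methoxymethoxy)methyl]isobenzofuran-1(3H)-one (racemic), via open-chain potassium carboxylate 11 (not isolated)
Conditions: K2CO3 (3 equiv), DMSO, 100 °C; then aq. HCl to pH 3
Reagents that add atoms: none
Why: SNAr of a phenoxide on a 2-fluorobenzaldehyde; in base the lactol is open as the formyl carboxylate, so only the fluorine ortho to the aldehyde is activated (the other is meta to CHO and para to the non-activating carboxylate), and acidification re-closes ring D.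

Step 7
Reactants: 12 5-fluoro-4-(2-formyl-3-methoxy-5-methylphenoxy)-3-hydroxy-7-methoxy-6-[(methoxymethoxy)methyl]isobenzofuran-1(3H)-one (racemic)
Product: 13 5-fluoro-4-(2-formyl-6-iodo-3-methoxy-5-methylphenoxy)-3-hydroxy-7-methoxy-6-[(methoxymethoxy)methyl]isobenzofuran-1(3H)-one (racemic)
Conditions: NIS (1.05 equiv), TFA (0.2 equiv), MeCN, 0 °C → rt
Reagents that add atoms: N-iodosuccinimide, O=C1CCC(=O)N1I
Why: Electrophilic aromatic iodination, expected para to the methoxy group of ring A (the stronger donor; the aryloxy oxygen is attenuated by the electron-poor ring B), while ring B is too deactivated to react.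

Step 8
Reactants: 13 5-fluoro-4-(2-formyl-6-iodo-3-methoxy-5-methylphenoxy)-3-hydroxy-7-methoxy-6-[(methoxymethoxy)methyl]isobenzofuran-1(3H)-one (racemic)
Product: 14 4-[2-(dimethoxymethyl)-6-iodo-3-methoxy-5-methylphenoxy]-5-fluoro-6-(hydroxymethyl)-3,7-dimethoxyisobenzofuran-1(3H)-one (racemic)
Conditions: HCl (1.25 M in MeOH), HC(OMe)3, 45 °C
Reagents that add atoms: methanol, CO; trimethyl orthoformate, COC(OC)OC
Why: Acid-catalysed acetal chemistry in methanol should do three things at once: Fischer-type pseudo-ester formation at the lactol (3-methoxyphthalide, which locks ring D closed), dimethyl acetal formation at the ring A aldehyde, and methanolysis of the MOM ether.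

Step 9
Reactants: 14 4-[2-(dimethoxymethyl)-6-iodo-3-methoxy-5-methylphenoxy]-5-fluoro-6-(hydroxymethyl)-3,7-dimethoxyisobenzofuran-1(3H)-one (racemic)
Product: 15 {4-[2-(dimethoxymethyl)-6-iodo-3-methoxy-5-methylphenoxy]-5-fluoro-3,7-dimethoxy-1-oxo-1,3-dihydroisobenzofuran-6-yl}methyl acetate (racemic)
Conditions: Ac2O, pyridine, DMAP (cat.), CH2Cl2, 0 °C → rt
Reagents that add atoms: acetic anhydride, CC(=O)OC(C)=O
Why: Acylation of the only free hydroxyl group, a primary benzylic alcohol, to install the acetate of the target.

Step 10
Reactants: 15 {4-[2-(dimethoxymethyl)-6-iodo-3-methoxy-5-methylphenoxy]-5-fluoro-3,7-dimethoxy-1-oxo-1,3-dihydroisobenzofuran-6-yl}methyl acetate (racemic)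
Product: 18 protected depsidone (racemic): galbinic acid carrying methyl ethers on both phenols and a dimethyl acetal at the ring A aldehyde and a methyl pseudo-ester (OMe on C3) at the lactol, via arylmagnesium chloride 16 (not isolated), via cesium carboxylate 17 (not isolated)
Conditions: iPrMgCl·LiCl (1.1 equiv), THF, −40 °C; CO2 (g), −40 → 0 °C; then Cs2CO3, DMSO, THF distilled off, 100 °C
Reagents that add atoms: carbon dioxide, O=C=O
Why: Proposed new method: iodine–magnesium exchange (Knochel type) at −40 °C turns the iodine-bearing ring A carbon into aryl Grignard 16, which adds to CO2 (new aryl–C bond), and carboxylate 17, once freed as its cesium salt in DMSO, adds through oxygen to C5 of ring B and expels fluoride by addition–elimination (new aryl–O bond), so that CO2 ends up inserted as O–C(=O) between the two arenes. The closest known reaction types are the carboxylation of functionalised arylmagnesium reagents and the SNAr O-arylation or lactonisation of carboxylates on activated fluoroarenes; their union in one operation and the closure of a depsidone ring in this way are not established. Ring C closes by a 7-exo-trig attack on the arene carbon, made possible because the ether oxygen holds carboxylate and C5 in a seven-membered array and because the Meisenheimer charge at C7a is taken up by the coplanar lactone carbonyl of ring D. No stereocentre is formed and the racemic acetal carbon C3 is not touched. Chemoselectivity of the Grignard stage (no attack on acetate or lactone or C–F, the last of which would give a dibenzofuran) rests on the low temperature and on the doubly ortho-substituted aryl–Mg bond, and site selectivity of the SNAr stage is given because C5–F is the only leaving group left. Magnesium and lithium cations bind the fluoride set free and so protect the acetate and the new aryl ester.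

Step 11
Reactants: 18 protected depsidone (racemic)
Product: 19 galbinic acid, racemic at the lactol carbon
Conditions: BCl3 (8 equiv), CH2Cl2, −78 → 0 °C; then H2O–THF, 0 °C
Reagents that add atoms: water, O
Why: Lewis-acid deprotection: BCl3 opens the dimethyl acetal to the aldehyde, cleaves the two aryl methyl ethers with chelation assistance (each is ortho to a carbonyl: ring A CHO and the ring D lactone), and ionises the pseudo-ester methoxy group so that aqueous work-up returns the lactol, while the acetate and the aryl ester of ring C are expected to survive.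

Step 12
Reactants: 19 galbinic acid, racemic at the lactol carbon
Product: 20 (3S)-O-[(1S)-1-(2-nitrophenyl)ethyl] acetal of galbinic acid
Conditions: (S)-1-(2-nitrophenyl)ethanol (3 equiv), CSA (cat.), 4 Å molecular sieves, 1,4-dioxane–toluene, 60 °C; chromatography
Reagents that add atoms: (S)-1-(2-nitrophenyl)ethanol, C[C@H](O)c1ccccc1[N+](=O)[O-]
Why: Acid-catalysed pseudo-ester (mixed acetal) formation of a 3-hydroxyphthalide through the phthalidyl oxocarbenium ion, which is attacked on both faces without control, so the two C3 epimers should form as diastereomers of the (S)-auxiliary and be separable on silica; the (3S) diastereomer 20 is collected and fixes the target configuration, while the (3R) diastereomer (same constitution, opposite configuration at the acetal carbon C3) is removed at this point and not carried forward.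

Step 13
Reactants: 20 (3S)-O-[(1S)-1-(2-nitrophenyl)ethyl] acetal of galbinic acid
Product: 21 galbinic acid, (S) at the lactol carbon
Conditions: hν (365 nm), MeCN, rt, neutral; low-temperature isolation
Reagents that add atoms: none
Why: Photolysis of a 1-(2-nitrophenyl)ethyl acetal (hydrogen abstraction by the excited nitro group, aci-nitro intermediate, collapse of the resulting hemiacetal) breaks only the auxiliary's own benzylic C–O bond under neutral conditions, so both C–O bonds of the lactol carbon and the (S) configuration fixed in step 12 are retained.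

**Compound list**

1 | 2,6-dimethoxy-4-methylbenzaldehyde | COc1cc(C)cc(OC)c1C=O | starting material
2 | 2-hydroxy-6-methoxy-4-methylbenzaldehyde | COc1cc(C)cc(O)c1C=O | intermediate
3 | 2,3-difluoro-6-methoxybenzaldehyde | COc1ccc(F)c(F)c1C=O | starting material
4 | (2,3-difluoro-6-methoxyphenyl)methanol | OCc1c(F)c(F)ccc1OC | intermediate
5 | 1,2-difluoro-4-methoxy-3-[(methoxymethoxy)methyl]benzene | COCOCc1c(F)c(F)ccc1OC | intermediate
6 | {2,3-difluoro-5-methoxy-4-[(methoxymethoxy)methyl]phenyl}lithium | COCOCc1c(F)c(F)c([Li])cc1OC | intermediate
7 | 2,3-difluoro-5-methoxy-4-[(methoxymethoxy)methyl]benzaldehyde | COCOCc1c(F)c(F)c(C=O)cc1OC | intermediate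
8 | lithium α-amino alkoxide of 7 with lithium [2-(dimethylamino)ethyl](methyl)amide (racemic) | COCOCc1c(F)c(F)c(C(O[Li])N(C)CCN(C)C)cc1OC | intermediate
9 | 8 lithiated at the ring carbon between the amino alkoxide carbon and the methoxy carbon (racemic) | COCOCc1c(F)c(F)c(C(O[Li])N(C)CCN(C)C)c([Li])c1OC | intermediate
10 | 4,5-difluoro-3-hydroxy-7-methoxy-6-[(methoxymethoxy)methyl]isobenzofuran-1(3H)-one (racemic) | COCOCc1c(OC)c2C(=O)OC(O)c2c(F)c1F | intermediate
11 | potassium 4-fluoro-2-formyl-3-(2-formyl-3-methoxy-5-methylphenoxy)-6-methoxy-5-[(methoxymethoxy)methyl]benzoate | COCOCc1c(OC)c(C(=O)[O-])c(C=O)c(Oc2cc(C)cc(OC)c2C=O)c1F.[K+] | intermediate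
12 | 5-fluoro-4-(2-formyl-3-methoxy-5-methylphenoxy)-3-hydroxy-7-methoxy-6-[(methoxymethoxy)methyl]isobenzofuran-1(3H)-one (racemic) | COCOCc1c(OC)c2C(=O)OC(O)c2c(Oc2cc(C)cc(OC)c2C=O)c1F | intermediate
13 | 5-fluoro-4-(2-formyl-6-iodo-3-methoxy-5-methylphenoxy)-3-hydroxy-7-methoxy-6-[(methoxymethoxy)methyl]isobenzofuran-1(3H)-one (racemic) | COCOCc1c(OC)c2C(=O)OC(O)c2c(Oc2c(I)c(C)cc(OC)c2C=O)c1F | intermediate
14 | 4-[2-(dimethoxymethyl)-6-iodo-3-methoxy-5-methylphenoxy]-5-fluoro-6-(hydroxymethyl)-3,7-dimethoxyisobenzofuran-1(3H)-one (racemic) | OCc1c(OC)c2C(=O)OC(OC)c2c(Oc2c(I)c(C)cc(OC)c2C(OC)OC)c1F | intermediate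
15 | {4-[2-(dimethoxymethyl)-6-iodo-3-methoxy-5-methylphenoxy]-5-fluoro-3,7-dimethoxy-1-oxo-1,3-dihydroisobenzofuran-6-yl}methyl acetate (racemic) | CC(=O)OCc1c(OC)c2C(=O)OC(OC)c2c(Oc2c(I)c(C)cc(OC)c2C(OC)OC)c1F | intermediate
16 | arylmagnesium chloride from 15 (MgCl in place of iodine; racemic) | CC(=O)OCc1c(OC)c2C(=O)OC(OC)c2c(Oc2c([Mg]Cl)c(C)cc(OC)c2C(OC)OC)c1F | intermediate
17 | cesium 2-{[6-(acetoxymethyl)-5-fluoro-3,7-dimethoxy-1-oxo-1,3-dihydroisobenzofuran-4-yl]oxy}-3-(dimethoxymethyl)-4-methoxy-6-methylbenzoate (racemic) | CC(=O)OCc1c(OC)c2C(=O)OC(OC)c2c(Oc2c(C(=O)[O-])c(C)cc(OC)c2C(OC)OC)c1F.[Cs+] | intermediate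
18 | protected depsidone: galbinic acid with both phenols as methyl ethers, the ring A aldehyde as dimethyl acetal and the lactol as methyl pseudo-ester (racemic) | CC(=O)OCc1c(OC)c2C(=O)OC(OC)c2c3Oc4c(C(OC)OC)c(OC)cc(C)c4C(=O)Oc13 | intermediate
19 | galbinic acid, racemic at the lactol carbon | CC(=O)OCc1c(O)c2C(=O)OC(O)c2c3Oc4c(C=O)c(O)cc(C)c4C(=O)Oc13 | intermediate
20 | (3S)-O-[(1S)-1-(2-nitrophenyl)ethyl] acetal of galbinic acid | CC(=O)OCc1c(O)c2c(c3c1OC(=O)c1c(C)cc(O)c(C=O)c1O3)[C@@H](O[C@@H](C)c1ccccc1[N+](=O)[O-])OC2=O | intermediate
21 | galbinic acid, (S) at the lactol carbon | CC(=O)OCc1c(O)c2c(c3c1OC(=O)c1c(C)cc(O)c(C=O)c1O3)[C@@H](O)OC2=O | target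

**Step count and risks**

Total step count: 13. Longest linear sequence: 12 steps (3 → 21, steps 2 to 13); ring A is made in one step (1 → 2) and enters at step 6.

Steps most likely to fail:

Step 10 (Proposed new method). The carboxylate may be too weak a nucleophile for a fluoroarene activated only by the para lactone carbonyl, so the ring closure may stall at 17 or give way to cleavage of the acetate by fluoride or carbonate at the temperature needed. Fallback with known chemistry, from 15 and back at 18: the fluorine on ring B would first be exchanged for hydroxyl with acetohydroxamic acid and K2CO3 in DMSO at 80 °C (a known hydroxide surrogate for activated fluoroarenes that spares esters), giving {4-[2-(dimethoxymethyl)-6-iodo-3-methoxy-5-methylphenoxy]-5-hydroxy-3,7-dimethoxy-1-oxo-1,3-dihydroisobenzofuran-6-yl}methyl acetate F1. Iodine–magnesium exchange with iPrMgCl·LiCl (2.2 equiv, THF, −40 °C), CO2 and work-up at pH 4 would give 2-{[6-(acetoxymethyl)-5-hydroxy-3,7-dimethoxy-1-oxo-1,3-dihydroisobenzofuran-4-yl]oxy}-3-(dimethoxymethyl)-4-methoxy-6-methylbenzoic acid F2. The classical depsidone lactonisation of this hydroxy acid with DCC in toluene would then close ring C by acyl C–O bond formation and rejoin the route at 18.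

Step 7. Iodination may go to the other free ring A position (para to the aryloxy oxygen, ortho to methoxy) or at both positions, because both positions are activated by the same three donors and differ only in which oxygen is para. Fallback, from 1 and 10 and back at 13: iodination of the symmetric aldehyde 1 with NIS and catalytic TFA in MeCN can give only one ring-iodinated product, 3-iodo-2,6-dimethoxy-4-methylbenzaldehyde F3. BCl3 (1 equiv, CH2Cl2, −78 °C) would then remove the methyl group of the more hindered methoxy group (the one between the formyl group and iodine, twisted out of the ring plane) to give 2-hydroxy-3-iodo-6-methoxy-4-methylbenzaldehyde F4. SNAr of F4 with 10 under the conditions of step 6 would rejoin the route at 13 with the iodine position fixed by construction.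

Step 6. The substitution may be too slow, because the electrophile is an anion, its reacting carbon is para to a methoxy group, and both partners are ortho-substituted; prolonged heating may then degrade the aldehydes. Fallback, from 10 and back at 12: alkylation of the ring-opened carboxylate of 10 with MeI and K2CO3 in DMF would give the open-chain normal ester, methyl 3,4-difluoro-2-formyl-6-methoxy-5-[(methoxymethoxy)methyl]benzoate F5. This neutral 2-fluorobenzaldehyde should take up phenol 2 (K2CO3, DMF, 80 °C) at the fluorine ortho to the aldehyde to give methyl 4-fluoro-2-formyl-3-(2-formyl-3-methoxy-5-methylphenoxy)-6-methoxy-5-[(methoxymethoxy)methyl]benzoate F6. Hydrolysis with LiOH in THF–water (assisted by the neighbouring aldehyde) and acidification would rejoin the route at 12.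

**Further compounds**

F1 | step 10 | {4-[2-(dimethoxymethyl)-6-iodo-3-methoxy-5-methylphenoxy]-5-hydroxy-3,7-dimethoxy-1-oxo-1,3-dihydroisobenzofuran-6-yl}methyl acetate (racemic) | CC(=O)OCc1c(OC)c2C(=O)OC(OC)c2c(Oc2c(I)c(C)cc(OC)c2C(OC)OC)c1O
F2 | step 10 | 2-{[6-(acetoxymethyl)-5-hydroxy-3,7-dimethoxy-1-oxo-1,3-dihydroisobenzofuran-4-yl]oxy}-3-(dimethoxymethyl)-4-methoxy-6-methylbenzoic acid (racemic) | CC(=O)OCc1c(OC)c2C(=O)OC(OC)c2c(Oc2c(C(=O)O)c(C)cc(OC)c2C(OC)OC)c1O
F3 | step 7 | 3-iodo-2,6-dimethoxy-4-methylbenzaldehyde | COc1cc(C)c(I)c(OC)c1C=O
F4 | step 7 | 2-hydroxy-3-iodo-6-methoxy-4-methylbenzaldehyde | COc1cc(C)c(I)c(O)c1C=O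
F5 | step 6 | methyl 3,4-difluoro-2-formyl-6-methoxy-5-[(methoxymethoxy)methyl]benzoate | COCOCc1c(OC)c(C(=O)OC)c(C=O)c(F)c1F
F6 | step 6 | methyl 4-fluoro-2-formyl-3-(2-formyl-3-methoxy-5-methylphenoxy)-6-methoxy-5-[(methoxymethoxy)methyl]benzoate | COCOCc1c(OC)c(C(=O)OC)c(C=O)c(Oc2cc(C)cc(OC)c2C=O)c1F
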